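The data were generated by integration with constants of no real substance; noise was put on by code.

Read the clock first. I have to choose which of these flasks to run next, and I leave the charge of X and L as it stands.

| flask | X | L | temperature | remark | time |
|---|---|---|---|---|---|
| dusk | 0.56 M | 0.60 equiv | 45 °C | run made earlier |  |
| midnight | 0.88 M | 0.60 equiv | 70 °C | run made earlier |  |
| Thursday's | 0.40 M | 0.600 equiv | 50 °C |  | 5.0 h |
| Sunday's | 0.40 M | 0.600 equiv | 90 °C |  | 5.0 h |
| Tuesday's | 0.40 M | 0.600 equiv |  | at 50 °C until 1.5 h, from then on at 90 °C | 5.0 h |
| Saturday's | 0.40 M | 0.600 equiv | 70 °C |  | 5.0 h |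

dusk run (percent of the X charged)

| time / h | Q / % | X / % |
|---|---|---|
| 0.417 | 4 | 98 |
| 0.667 | 4 | 93 |
| 1.00 | 4 | 95 |
| 2.00 | 12 | 90 |
| 3.00 | 16 | 88 |
| 5.00 | 19 | 79 |

midnight run (percent of the X charged)

| time / min | Q / % | X / % |
|---|---|---|
| 20.0 | 26 | 77 |
| 30.0 | 26 | 66 |
| 60.0 | 34 | 55 |
| 80.0 | 44 | 57 |
| 120 | 46 | 48 |

(each reading ± 2 percentage points)

- reactions considered so far: X + L -> Q + G; Q + G -> E

1. the flask with the highest amount of Q, in percent of the X charged ("all alike" if they lie within 1.5 percentage points) (Thursday's / Sunday's / Tuesday's / Saturday's / all alike)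
2. final Q, as a percentage of the X charged, in Thursday's
3. final Q, as a percentage of the X charged, in Sunday's
4. final Q, as a percentage of the X charged, in Tuesday's
5. final Q, as a percentage of the X charged, in Saturday's

1. I take each step's rate as the product of two concentrations. At equal temperature and equivalents, a run charged more thinly then passes through the same percentages more slowly, in the ratio of the charges. I name that ratio the clock factor s, the starting concentration of X in the new flask over that in an earlier run, which turns the new flask's time into the earlier run's time: for Saturday's against midnight, s = 0.455.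

2. Saturday's 5.0 h therefore reads 136 min on the midnight clock, a little later than the last reading at 120 min, which shows Q 46% and X 48%, each reading with a standard deviation of 2 percentage points. So I commit to Q a little above 46% in Saturday's.

3. L is the limiting reagent: each X lost takes one L, so Q plus E cannot pass 60.0% of the X charged. Sunday's and Tuesday's, which both reach 90 °C, have no earlier run at that temperature, so s does not reach them. They can pass Q 46% only if they lose less than 14 points to E, and the last midnight readings of X and Q, taken at 70 °C, leave 6 points unaccounted for, a figure that carries their scatter. I expect Sunday's and Tuesday's to lose more than that, and Thursday's to stay near the dusk reading of 19%.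

4. So I run Saturday's.

The forecast also names Saturday's, with Q 22% in Thursday's, 28% in Sunday's, 31% in Tuesday's and 45% in Saturday's, and says of the loss step “its temperature dependence is a guess”.

The flasks give Q 23.9% in Thursday's, 29.2% in Sunday's, 35.1% in Tuesday's and 47.0% in Saturday's, so Saturday's stands highest.

    X + L → Q + G (k = 0.00280 M⁻¹ s⁻¹, Ea = 86.0 kJ mol⁻¹)
    Q + G → E (k = 2.80 × 10⁻⁴ M⁻¹ s⁻¹, Ea = 76.0 kJ mol⁻¹)
    (constants at 90 °C)

In Saturday's at 0.925 h, the half-life of L by the first step is 1.2 h, or 33.8 min on the midnight clock, while that of Q by the second step is far longer at 28 h, and longer than the 5.0 h of the flask. At 5.00 h, Saturday's makes Q 1.02 times as fast as it uses it up.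

The same flask as Saturday's read at 80 min sits at 36.4 min on the midnight clock, between the readings at 30.0 min and 60.0 min, so Q should lie between 26% and 34%. The computed value is 32.9%.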